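**Plan**

1. Retrosynthesis: the butenolide is cut first at O–C16 and C18–C19, which removes CO2 and leaves a (17Z)-18-iodoalkene next to a cis-15,16-epoxide. C13–C14 is then cut into a core 2-metallo-1-alkene and a C14–C18 α-chloro aldehyde, and the core is traced back to (+)-larixol.
2. Enabling feature: the ring O–C19(=O)–C18=C17–C16 is CO2 spanning the three-carbon unit C16–C17=C18. The Z alkene holds a C18 carbanion cis to C16, and C16, allylic and part of an epoxide ring with C15, is the electrophile; the epoxide oxygen ends as the 15-OH.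
3. Forward, core: larixol → C13 methyl ketone (chain cut); ring B is hydrated at C8 through the 8α-epoxide; the 4α-methyl is hydroxylated by 6α-OH-directed C–H silylation and oxidation; then the trisylhydrazone is made.
4. Forward, side chain: propargyl alcohol → (Z)-3-iodo-2-methylacrolein → auxiliary-controlled chloroacetate syn-aldol → α-chloro aldehyde.
5. Union by Shapiro vinyl-anion addition (C13–C14), then chloride → cis-epoxide, one-pot lithiation/CO2/acid lactonisation (the butenolide ring is closed last), and desilylation.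
6. Stereochemistry: C5, C6, C9, C10 from larixol; C8 by α-face epoxidation; C4 by proximity of the 6α-oxygen to the 4α-methyl; C15/C16 by the oxazolidinone; C14 by Cornforth addition; C15 and C16 are each inverted once (epoxide closure, lactonisation).

Key step: step 20

Remark: (+)-larixol, taken as (13S)-labda-8(17),14-diene-6α,13-diol, is assumed to be a purchasable starting material; its C13 configuration is lost in step 1 and does not matter.
Remark on numbering: decalin C1–C10 as in labdanes (10β-CH3, 5α-H, chain β at C9), chain C11–C19 with C19 the lactone carbonyl; other carbons are named by position (4α-CH2OH, 4β-CH3, 8β-CH3, 13-methylidene, 17-CH3).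

**Route**

Step 1
Reactants: 1 (+)-larixol
Product: 2 methyl ketone (6α-hydroxy-8-methylidene core; C9 chain CH2CH2COCH3)
Conditions: KMnO4, MgSO4, acetone/H2O, 0 → 23 °C
Reagents that add atoms: none
Why: Permanganate dihydroxylation of the vinyl group and glycol cleavage of the resulting triol degrade the tertiary vinyl carbinol to the C13 methyl ketone (oxidative cleavage), while the more hindered ring B methylidene and the crowded 6α-hydroxyl react more slowly.

Step 2
Reactants: 2 methyl ketone
Product: 3 C13 ethylene ketal of 2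
Conditions: ethylene glycol, PPTS (cat.), benzene, reflux (Dean–Stark)
Reagents that add atoms: ethylene glycol, OCCO
Why: Acid-catalysed ketalisation masks the C13 ketone against the hydride and silane steps that follow, and the mild acid leaves the exocyclic alkene in place.

Step 3
Reactants: 3 C13 ethylene ketal
Product: 4 8α-spiro-epoxide (epoxide oxygen on the α face of C8)
Conditions: mCPBA, NaHCO3, CH2Cl2, 0 °C
Reagents that add atoms: mCPBA, OOC(=O)c1cccc(Cl)c1
Why: Prilezhaev epoxidation takes place on the α face of the C8 methylidene, because the β face is screened by the axial C10 methyl and the homoallylic 6α-hydroxyl hydrogen-bonds the peracid on the α side, which places the epoxide oxygen 8α.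

Step 4
Reactants: 4 8α-spiro-epoxide
Product: 5 6α,8α-diol (8β-CH3) C13 ketal
Conditions: LiAlH4, THF, reflux
Reagents that add atoms: none
Why: Hydride opens the spiro-epoxide by SN2 attack at its unsubstituted CH2 carbon (reductive epoxide opening), which leaves the oxygen on C8 with unchanged configuration and gives the 8α-hydroxy-8β-methyl centre.

Step 5
Reactants: 5 6α,8α-diol C13 ketal
Product: 7 oxasilinane (Et2Si bridging O6 and the 4α-CH2), via 6-O-diethylsilyl ether 6 (not isolated)
Conditions: Et2SiH2 (1.2 equiv), [Ir(cod)OMe]2 (cat.), THF, 23 °C; then [Rh(cod)Cl]2 (cat.), Xantphos, norbornene, THF, 100 °C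
Reagents that add atoms: diethylsilane, CC[SiH2]CC
Why: Dehydrogenative O-silylation of the secondary 6α-hydroxyl followed by rhodium-catalysed hydroxyl-directed δ-C–H silylation of a methyl group closes a six-membered oxasilinane; the equatorial 6α oxygen lies parallel to the equatorial 4α-methyl across C5, no γ C–H exists (C4, C8 and C10 are fully substituted) and the axial 4β, 8β and 10β methyls are out of reach, so C4 becomes a stereocentre with the silylmethyl group α.

Step 6
Reactants: 7 oxasilinane
Product: 8 triol (4α-CH2OH, 6α-OH, 8α-OH) C13 ketal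
Conditions: H2O2 (30% aq.), KHCO3, KF, THF/MeOH, 50 °C
Reagents that add atoms: hydrogen peroxide, OO
Why: Tamao–Fleming oxidation replaces the C–Si bond by C–OH and hydrolyses the Si–O bond, which gives the 1,4-diol without touching the ketal.

Step 7
Reactants: 8 triol C13 ketal
Product: 9 bis-TBS ether (4α-CH2OTBS, 6α-OTBS, 8α-OH free) C13 ketal
Conditions: TBSOTf (2.3 equiv), 2,6-lutidine, CH2Cl2, −78 → 0 °C
Reagents that add atoms: tert-butyldimethylsilyl triflate, CC(C)(C)[Si](C)(C)OS(=O)(=O)C(F)(F)F
Why: Silyl triflate silylation protects the primary and the secondary hydroxyl, while the tertiary equatorial 8α-hydroxyl flanked by C9 and the 8β-methyl is too hindered to react at low temperature.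

Step 8
Reactants: 9 bis-TBS ether C13 ketal
Product: 11 (E)-2,4,6-triisopropylbenzenesulfonylhydrazone of the C13 ketone, via methyl ketone 10 (not isolated)
Conditions: PPTS (cat.), THF/H2O, 40 °C; then 2,4,6-triisopropylbenzenesulfonyl hydrazide, THF, 23 °C
Reagents that add atoms: 2,4,6-triisopropylbenzenesulfonyl hydrazide, CC(C)c1cc(C(C)C)c(S(=O)(=O)NN)c(C(C)C)c1
Why: Mild acid hydrolysis of the dioxolane frees the methyl ketone, which condenses with the sulfonyl hydrazide (hydrazone formation) to the substrate for the Shapiro reaction; the E isomer with the sulfonamide nitrogen syn to the methyl group is the less crowded one.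

Step 9
Reactants: 12 propargyl alcohol
Product: 14 (Z)-3-iodo-2-methylprop-2-en-1-ol, via (Z)-vinylmagnesium alkoxide 13 (not isolated)
Conditions: MeMgBr (2.5 equiv), CuI (cat.), Et2O/THF, −10 → 23 °C; then I2, −10 °C
Reagents that add atoms: methylmagnesium bromide, C[Mg]Br; iodine, [I][I]
Why: Copper-catalysed carbomagnesiation of the propargylic magnesium alkoxide is an anti addition that places methyl on the internal carbon and magnesium on the terminal carbon cis to the CH2O group in a five-membered chelate, and iodinolysis of the C–Mg bond with retention gives the Z-iodoalkene.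

Step 10
Reactants: 14 (Z)-3-iodo-2-methylprop-2-en-1-ol
Product: 15 (Z)-3-iodo-2-methylprop-2-enal
Conditions: MnO2, CH2Cl2, 23 °C, dark
Reagents that add atoms: none
Why: MnO2 oxidises the allylic alcohol to the enal (allylic oxidation) under neutral conditions that do not isomerise the Z double bond.

Step 11
Reactants: 16 (R)-4-benzyl-2-oxazolidinone; 17 chloroacetyl chloride
Product: 19 (R)-4-benzyl-3-(chloroacetyl)oxazolidin-2-one, via lithium oxazolidinide 18 (not isolated)
Conditions: n-BuLi, THF, −78 °C; then 17, −78 → 0 °C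
Reagents that add atoms: none
Why: N-acylation of the lithiated oxazolidinone with the acid chloride at low temperature is faster than displacement of the alkyl chloride.

Step 12
Reactants: 19 (R)-4-benzyl-3-(chloroacetyl)oxazolidin-2-one; 15 (Z)-3-iodo-2-methylprop-2-enal
Product: 21 syn aldol adduct (2R,3S,4Z), via (Z)-boron enolate 20 (not isolated)
Conditions: Bu2BOTf, Et3N, Et2O, −78 → 0 °C; then 15, −78 → 0 °C; H2O2, MeOH, pH 7 buffer, 0 °C
Reagents that add atoms: none
Why: Evans syn aldol reaction, in which the Z-boron enolate adds through a closed chair (Zimmerman–Traxler) transition state on the enolate face opposite the benzyl group, which sets C15 (R, chloride) and C16 (S, hydroxyl) in the 15,16-syn relationship.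

Step 13
Reactants: 21 syn aldol adduct
Product: 22 (2R,3S,4Z)-2-chloro-3-hydroxy-5-iodo-N-methoxy-N,4-dimethylpent-4-enamide
Conditions: MeNHOMe·HCl, AlMe3, CH2Cl2, −20 → 0 °C
Reagents that add atoms: N,O-dimethylhydroxylamine hydrochloride, Cl.CNOC
Why: Aluminium amide transamidation, assisted by the free β-hydroxyl, exchanges the auxiliary for the N-methoxy-N-methylamide (Weinreb amide) without touching the α-chloride or the stereocentres.

Step 14
Reactants: 22 Weinreb amide
Product: 23 3-O-triethylsilyl ether of 22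
Conditions: TESCl, imidazole, DMF, 0 → 23 °C
Reagents that add atoms: chlorotriethylsilane, CC[Si](Cl)(CC)CC
Why: Silylation of the secondary hydroxyl blocks retro-aldol cleavage and installs a group that can later be removed in the presence of TBS ethers.

Step 15
Reactants: 23 silylated Weinreb amide
Product: 24 (2R,3S,4Z)-2-chloro-5-iodo-4-methyl-3-(triethylsilyloxy)pent-4-enal
Conditions: i-Bu2AlH, THF, −78 °C; aqueous Rochelle salt
Reagents that add atoms: none
Why: Hydride reduction of the Weinreb amide stops at the chelated tetrahedral aluminium intermediate, which gives the α-chloro aldehyde on cold work-up without epimerisation of C15.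

Step 16
Reactants: 11 trisylhydrazone; 24 α-chloro aldehyde
Product: 27 coupled allylic alcohol (14S,15S,16S; 15-chloro; 16-OTES; 13-methylidene), via vinyllithium 25 (not isolated), via vinylmagnesium bromide 26 (not isolated)
Conditions: n-BuLi (3.1 equiv), THF, −78 → 0 °C; MgBr2·OEt2, −78 °C; then 24, −78 °C
Reagents that add atoms: none
Why: Shapiro reaction, in which double deprotonation of the hydrazone (N–H and the syn methyl group) and loss of sulfinate and N2 give the 2-lithio-1-alkene, which after transmetalation to magnesium (to avoid iodine–metal exchange and enolisation) adds to the α-chloro aldehyde by the Cornforth model with C–Cl anti to C=O and attack past the small hydrogen, setting 14S anti to the chloride.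

Step 17
Reactants: 27 coupled allylic alcohol
Product: 28 14-O-TBS ether of 27
Conditions: TBSOTf (1.3 equiv), 2,6-lutidine, CH2Cl2, −78 °C
Reagents that add atoms: tert-butyldimethylsilyl triflate, CC(C)(C)[Si](C)(C)OS(=O)(=O)C(F)(F)F
Why: Silyl triflate silylation caps the new secondary C14 hydroxyl so that it cannot displace the neighbouring chloride later, and the hindered tertiary 8α-hydroxyl is left untouched at −78 °C.

Step 18
Reactants: 28 14-O-TBS ether
Product: 29 16-alcohol (14-OTBS, 15-chloro, 16-OH)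
Conditions: PPTS, MeOH/CH2Cl2, 0 °C
Reagents that add atoms: none
Why: Acid-catalysed methanolysis cleaves the triethylsilyl ether much faster than the bulkier tert-butyldimethylsilyl ethers (selective desilylation).

Step 19
Reactants: 29 16-alcohol
Product: 30 cis-15,16-epoxide (15S,16S) with the (17Z)-18-iodoalkene
Conditions: K2CO3, MeOH, 0 → 23 °C
Reagents that add atoms: none
Why: Intramolecular Williamson reaction, in which the C16 alkoxide displaces the C15 chloride by backside attack (3-exo-tet), inverting C15 and giving from the 15,16-syn chlorohydrin the cis-epoxide with its oxygen on the face that the C15 hydroxyl of the target occupies.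

Step 20
Reactants: 30 cis-15,16-epoxide
Product: 33 tris-TBS butenolide (14S,15S,16R), via C18 vinyllithium 31 (not isolated), via (Z)-epoxy acid 32 (not isolated)
Conditions: t-BuLi (3.2 equiv), Et2O, −78 °C; CO2 (gas), −78 → 0 °C; then CSA, CH2Cl2, 0 → 23 °C
Reagents that add atoms: carbon dioxide, O=C=O
Why: Iodine–lithium exchange at C18 occurs with retention of the Z geometry, the vinyllithium is carboxylated by CO2 to give the C18–C19 bond, and on acidification the (Z)-carboxylic acid opens the protonated cis-15,16-epoxide at C16 to give the O–C16 bond. The closest known reaction types are the carboxylation of alkenyllithiums and the acid-promoted lactonisation of (Z)-γ,δ-epoxy-α,β-unsaturated acids to 5-(1-hydroxyalkyl)butenolides. The butenolide ring (O–C19–C18=C17–C16) closes in the 5-exo-tet mode, and no other ring is formed. C16 is set by stereospecific SN2 inversion at the epoxide carbon (16S in the epoxide becomes 16R), and C15 keeps the epoxide oxygen with unchanged spatial arrangement as the free 15S hydroxyl. The step needs attack at C16 and not at C15: the Z alkene holds the carboxyl within bonding distance of C16, C16 is the allylic and more easily ionised epoxide carbon, and closure at C15 would be a 6-endo process. The vinyl anion should survive next to the epoxide because its C–Li bond lies in the alkene plane, orthogonal to the π system that would have to expel the epoxide oxygen, and because exchange at −78 °C is faster than attack of t-BuLi on the epoxide.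

Step 21
Reactants: 33 tris-TBS butenolide
Product: 34 CNP0301623.1 (target)
Conditions: HF·pyridine, pyridine, THF, 0 → 23 °C
Reagents that add atoms: none
Why: Fluoride-induced cleavage of the three silyl ethers (desilylation) under buffered acidic conditions frees the hydroxyls without epimerising C16 or opening the butenolide.

**Compound list**

1 | (+)-larixol, (13S)-labda-8(17),14-diene-6α,13-diol | C=C[C@@](C)(O)CC[C@@H]1[C@@]2(C)CCCC(C)(C)[C@@H]2[C@@H](O)CC1=C | starting material
2 | methyl ketone: 6α-hydroxy-8-methylidene core, C9 chain CH2CH2COCH3 | CC(=O)CC[C@@H]1[C@@]2(C)CCCC(C)(C)[C@@H]2[C@@H](O)CC1=C | intermediate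
3 | C13 ethylene ketal (2-methyl-1,3-dioxolan-2-yl) of 2 | CC1(CC[C@@H]2[C@@]3(C)CCCC(C)(C)[C@@H]3[C@@H](O)CC2=C)OCCO1 | intermediate
4 | 8α-spiro-epoxide of 3 (oxygen α, CH2 β) | CC1(CC[C@@H]2[C@@]3(C)CCCC(C)(C)[C@@H]3[C@@H](O)C[C@@]2(C4)O4)OCCO1 | intermediate
5 | 6α,8α-diol (8β-CH3), C13 ketal | CC1(CC[C@@H]2[C@@]3(C)CCCC(C)(C)[C@@H]3[C@@H](O)C[C@@]2(C)O)OCCO1 | intermediate
6 | 6-O-diethylsilyl (Si–H) ether of 5 | CC1(CC[C@@H]2[C@@]3(C)CCCC(C)(C)[C@@H]3[C@@H](O[SiH](CC)CC)C[C@@]2(C)O)OCCO1 | intermediate (not isolated)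
7 | oxasilinane: Et2Si bridging O6 and the 4α-CH2 (ring O6–C6–C5–C4–CH2–Si), 8α-OH, C13 ketal | CC1(CC[C@@H]2[C@@]3(C)CCC[C@@](C)(C[Si]4(CC)CC)[C@@H]3[C@@H](O4)C[C@@]2(C)O)OCCO1 | intermediate
8 | triol: 4α-CH2OH, 6α-OH, 8α-OH, C13 ketal | CC1(CC[C@@H]2[C@@]3(C)CCC[C@@](C)(CO)[C@@H]3[C@@H](O)C[C@@]2(C)O)OCCO1 | intermediate
9 | bis-TBS ether: 4α-CH2OTBS, 6α-OTBS, 8α-OH, C13 ketal | CC1(CC[C@@H]2[C@@]3(C)CCC[C@@](C)(CO[Si](C)(C)C(C)(C)C)[C@@H]3[C@@H](O[Si](C)(C)C(C)(C)C)C[C@@]2(C)O)OCCO1 | intermediate
10 | C13 methyl ketone with 4α-CH2OTBS, 6α-OTBS, 8α-OH | CC(=O)CC[C@@H]1[C@@]2(C)CCC[C@@](C)(CO[Si](C)(C)C(C)(C)C)[C@@H]2[C@@H](O[Si](C)(C)C(C)(C)C)C[C@@]1(C)O | intermediate (not isolated)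
11 | (E)-2,4,6-triisopropylbenzenesulfonylhydrazone of 10 | C/C(CC[C@@H]1[C@@]2(C)CCC[C@@](C)(CO[Si](C)(C)C(C)(C)C)[C@@H]2[C@@H](O[Si](C)(C)C(C)(C)C)C[C@@]1(C)O)=N\NS(=O)(=O)c1c(C(C)C)cc(C(C)C)cc1C(C)C | intermediate
12 | propargyl alcohol | C#CCO | starting material
13 | (Z)-vinylmagnesium alkoxide: bromomagnesium (Z)-3-(bromomagnesio)-2-methylprop-2-en-1-olate | Br[Mg]OC/C(C)=C\[Mg]Br | intermediate (not isolated)
14 | (Z)-3-iodo-2-methylprop-2-en-1-ol | OC/C(C)=C\I | intermediate
15 | (Z)-3-iodo-2-methylprop-2-enal | O=C/C(C)=C\I | intermediate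
16 | (R)-4-benzyl-2-oxazolidinone | O=C1N[C@H](Cc2ccccc2)CO1 | starting material
17 | chloroacetyl chloride | ClCC(Cl)=O | starting material
18 | lithium (R)-4-benzyl-2-oxooxazolidin-3-ide | [Li]N1[C@H](Cc2ccccc2)COC1=O | intermediate (not isolated)
19 | (R)-4-benzyl-3-(chloroacetyl)oxazolidin-2-one | O=C(CCl)N1[C@H](Cc2ccccc2)COC1=O | intermediate
20 | (Z)-dibutylboron enolate of 19 | CCCCB(CCCC)O/C(=C\Cl)N1[C@H](Cc2ccccc2)COC1=O | intermediate (not isolated)
21 | (R)-4-benzyl-3-[(2R,3S,4Z)-2-chloro-3-hydroxy-5-iodo-4-methylpent-4-enoyl]oxazolidin-2-one | O=C([C@H](Cl)[C@@H](O)/C(C)=C\I)N1[C@H](Cc2ccccc2)COC1=O | intermediate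
22 | (2R,3S,4Z)-2-chloro-3-hydroxy-5-iodo-N-methoxy-N,4-dimethylpent-4-enamide | CON(C)C(=O)[C@H](Cl)[C@@H](O)/C(C)=C\I | intermediate
23 | (2R,3S,4Z)-2-chloro-5-iodo-N-methoxy-N,4-dimethyl-3-(triethylsilyloxy)pent-4-enamide | CON(C)C(=O)[C@H](Cl)[C@@H](O[Si](CC)(CC)CC)/C(C)=C\I | intermediate
24 | (2R,3S,4Z)-2-chloro-5-iodo-4-methyl-3-(triethylsilyloxy)pent-4-enal | O=C[C@H](Cl)[C@@H](O[Si](CC)(CC)CC)/C(C)=C\I | intermediate
25 | C13 vinyllithium of the bis-TBS core (8-O-lithium alkoxide) | [Li]C(=C)CC[C@@H]1[C@@]2(C)CCC[C@@](C)(CO[Si](C)(C)C(C)(C)C)[C@@H]2[C@@H](O[Si](C)(C)C(C)(C)C)C[C@@]1(C)O[Li] | intermediate (not isolated)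
26 | C13 vinylmagnesium bromide of the bis-TBS core | Br[Mg]C(=C)CC[C@@H]1[C@@]2(C)CCC[C@@](C)(CO[Si](C)(C)C(C)(C)C)[C@@H]2[C@@H](O[Si](C)(C)C(C)(C)C)C[C@@]1(C)O[Li] | intermediate (not isolated)
27 | coupled allylic alcohol: 13-methylidene, (14S)-OH, (15S)-Cl, (16S)-OTES, (17Z)-18-iodo; core 4α-CH2OTBS, 6α-OTBS, 8α-OH | C=C(CC[C@@H]1[C@@]2(C)CCC[C@@](C)(CO[Si](C)(C)C(C)(C)C)[C@@H]2[C@@H](O[Si](C)(C)C(C)(C)C)C[C@@]1(C)O)[C@H](O)[C@H](Cl)[C@@H](O[Si](CC)(CC)CC)/C(C)=C\I | intermediate
28 | 14-O-TBS ether of 27 | C=C(CC[C@@H]1[C@@]2(C)CCC[C@@](C)(CO[Si](C)(C)C(C)(C)C)[C@@H]2[C@@H](O[Si](C)(C)C(C)(C)C)C[C@@]1(C)O)[C@H](O[Si](C)(C)C(C)(C)C)[C@H](Cl)[C@@H](O[Si](CC)(CC)CC)/C(C)=C\I | intermediate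
29 | 16-alcohol: 14-OTBS, 15-chloro, 16-OH (14,15-anti, 15,16-syn) | C=C(CC[C@@H]1[C@@]2(C)CCC[C@@](C)(CO[Si](C)(C)C(C)(C)C)[C@@H]2[C@@H](O[Si](C)(C)C(C)(C)C)C[C@@]1(C)O)[C@H](O[Si](C)(C)C(C)(C)C)[C@H](Cl)[C@@H](O)/C(C)=C\I | intermediate
30 | cis-(15S,16S)-epoxide, 14-OTBS, (17Z)-18-iodoalkene | C=C(CC[C@@H]1[C@@]2(C)CCC[C@@](C)(CO[Si](C)(C)C(C)(C)C)[C@@H]2[C@@H](O[Si](C)(C)C(C)(C)C)C[C@@]1(C)O)[C@H](O[Si](C)(C)C(C)(C)C)[C@H]3O[C@H]3/C(C)=C\I | intermediate
31 | C18 vinyllithium of 30 (8-O-lithium alkoxide) | C=C(CC[C@@H]1[C@@]2(C)CCC[C@@](C)(CO[Si](C)(C)C(C)(C)C)[C@@H]2[C@@H](O[Si](C)(C)C(C)(C)C)C[C@@]1(C)O[Li])[C@H](O[Si](C)(C)C(C)(C)C)[C@H]3O[C@H]3/C(C)=C\[Li] | intermediate (not isolated)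
32 | (17Z)-15,16-epoxy-19-oic acid (lithium salt before acidification) | C=C(CC[C@@H]1[C@@]2(C)CCC[C@@](C)(CO[Si](C)(C)C(C)(C)C)[C@@H]2[C@@H](O[Si](C)(C)C(C)(C)C)C[C@@]1(C)O)[C@H](O[Si](C)(C)C(C)(C)C)[C@H]3O[C@H]3/C(C)=C\C(=O)O | intermediate (not isolated)
33 | tris-TBS butenolide: (14S)-OTBS, (15S)-OH, (16R)-butenolide; core 4α-CH2OTBS, 6α-OTBS, 8α-OH | C=C(CC[C@@H]1[C@@]2(C)CCC[C@@](C)(CO[Si](C)(C)C(C)(C)C)[C@@H]2[C@@H](O[Si](C)(C)C(C)(C)C)C[C@@]1(C)O)[C@H](O[Si](C)(C)C(C)(C)C)[C@@H](O)[C@@H]1OC(=O)C=C1C | intermediate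
34 | CNP0301623.1 | C=C(CC[C@@H]1[C@@]2(C)CCC[C@@](C)(CO)[C@@H]2[C@@H](O)C[C@@]1(C)O)[C@H](O)[C@@H](O)[C@@H]1OC(=O)C=C1C | target

**Summary**

Total step count: 21.
Longest linear sequence: 14 steps (steps 1–8 and 16–21, from larixol); the side-chain branch is steps 9–15.

**Steps most likely to fail**

Step 5. The C–H silylation may stall: the silyl hydride on the crowded 6α oxygen is shielded by the very methyl group it must reach, and the free tertiary hydroxyl may take up silane or bind the catalyst, so that only diol is recovered after oxidation. The fallback replaces metal-catalysed silylation by an alkoxy-radical 1,5-hydrogen transfer (Barton nitrite photolysis); it sets out from compound 3 and comes back at compound 8. Compound 3 is nitrosated (NOCl, pyridine, −20 °C) to the 6α-nitrite ester F1. Irradiation (Hg lamp, benzene) gives the 6α-alkoxy radical, which abstracts hydrogen from the 4α-methyl through a six-membered transition state; recombination with NO and tautomerisation give the 4α-carbaldoxime F2. Aqueous TiCl3/NH4OAc cleaves the oxime to the aldehyde, which closes onto the 6α-hydroxyl as the five-membered lactol F3. mCPBA then gives the 8α-spiro-epoxy lactol F4, and LiAlH4 reduces lactol and epoxide together to triol 8.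

Step 16. The basic vinyl metal may enolise the α-chloro aldehyde or expel its β-silyloxy group, and facial selectivity at C14 may be eroded by the β-substituent. The fallback replaces aldehyde addition by acylation and reagent-controlled reduction; it sets out from compounds 11 and 23 and comes back at compound 27. The vinylmagnesium reagent 26, made from 11 as in step 16, is added to Weinreb amide 23 to give the α-chloro enone F5, the tetrahedral chelate protecting the product until work-up. Corey–Bakshi–Shibata reduction with (S)-2-methyl-CBS-oxazaborolidine and BH3·SMe2, chosen on the premise that the 1,1-disubstituted alkenyl group acts as the larger ketone substituent, should then give the 14S alcohol 27 under catalyst control.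

Step 20. The vinyllithium may be consumed before carboxylation by proton transfer or by attack of the organolithium on the allylic epoxide, and the crude acid may lactonise incompletely. The fallback replaces lithiation and CO2 capture by a magnesium-based formylation followed by oxidative lactonisation; it sets out from compound 30 and comes back at compound 33. Iodine–magnesium exchange with i-PrMgCl·LiCl (THF, −20 °C) and quenching with DMF give the (17Z)-epoxy enal F6. Pinnick oxidation (NaClO2, NaH2PO4, 2-methyl-2-butene, t-BuOH/H2O) gives acid 32, which should close to butenolide 33 under the buffered acidic conditions or on brief treatment with CSA.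

Further compounds
F1 | step 5 | 6α-nitrite ester of 3 | CC1(CC[C@@H]2[C@@]3(C)CCCC(C)(C)[C@@H]3[C@@H](ON=O)CC2=C)OCCO1
F2 | step 5 | 4α-carbaldoxime (6α-OH, 8-methylidene, C13 ketal) | CC1(CC[C@@H]2[C@@]3(C)CCC[C@@](C)(C=NO)[C@@H]3[C@@H](O)CC2=C)OCCO1
F3 | step 5 | five-membered lactol bridging the 4α-carbon and O6 (8-methylidene, C13 ketal) | CC1(CC[C@@H]2[C@@]3(C)CCC[C@@](C)(C(O)O4)[C@@H]3[C@@H]4CC2=C)OCCO1
F4 | step 5 | 8α-spiro-epoxide of lactol F3 | CC1(CC[C@@H]2[C@@]3(C)CCC[C@@](C)(C(O)O4)[C@@H]3[C@@H]4C[C@@]2(C5)O5)OCCO1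
F5 | step 16 | α-chloro enone: 13-methylidene-14-oxo, (15R)-Cl, (16S)-OTES, (17Z)-18-iodo | C=C(CC[C@@H]1[C@@]2(C)CCC[C@@](C)(CO[Si](C)(C)C(C)(C)C)[C@@H]2[C@@H](O[Si](C)(C)C(C)(C)C)C[C@@]1(C)O)C(=O)[C@H](Cl)[C@@H](O[Si](CC)(CC)CC)/C(C)=C\I
F6 | step 20 | (17Z)-15,16-epoxy enal (C19 aldehyde), 14-OTBS | C=C(CC[C@@H]1[C@@]2(C)CCC[C@@](C)(CO[Si](C)(C)C(C)(C)C)[C@@H]2[C@@H](O[Si](C)(C)C(C)(C)C)C[C@@]1(C)O)[C@H](O[Si](C)(C)C(C)(C)C)[C@H]3O[C@H]3/C(C)=C\C=O
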